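**Plan**

1. Numbering is that of 1,4-benzodioxin: O1, C2 (bears CH2OH), C3 (bears the syringyl ring), O4, C4a, C5–C8, C8a; the propenal chain sits on C6. The retrosynthesis cuts first the C6–alkenyl bond (aryl triflate + alkenylboronate), then the aryl ether bond O4–C4a that closes the dioxane ring, then the C2–C3 bond (aldol). This leads back to syringaldehyde, [4-(benzyloxy)phenoxy]acetic acid and an oxazolidinone.
2. Enabling feature: O1 is para to C6 and C4a is ortho to O1. With OH on C6 in place of the chain, the benzo ring is a hydroquinone monoether. Its p-quinone monoketal makes C4a (either of the two equivalent carbons next to the ketal carbon C8a) an enone β-carbon that accepts the C3 oxygen, and loss of methanol restores the arene. The helper OH then becomes the triflate that brings in the chain.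
3. Forward: both benzene rings are bought. The aldol joins the two halves with O1–C8a already in place. The dioxane ring, the only ring made, closes in step 8. The chain enters at C6 by Suzuki coupling, and one acid step removes all protecting groups.
4. Stereochemistry: C2 and C3 (2S,3S; trans on the ring, syn/threo in the open chain) both come from the boron aldol directed by (R)-4-benzyl-1,3-oxazolidin-2-one. No bond to either carbon is broken afterwards. The E-alkene comes from the E-alkenylboronate.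

Key step: step 8

Assumption: 1, 3, 4 and 18 are taken as purchasable. In dienones 13–15 the ketal carbon is the future C8a and the carbonyl carbon the future C6.

**Route**

Step 1
Reactants: 1 syringaldehyde (4-hydroxy-3,5-dimethoxybenzaldehyde)
Product: 2 3,5-dimethoxy-4-(methoxymethoxy)benzaldehyde
Conditions: MOMCl, K2CO3, acetone, 0 °C to rt
Reagents that add atoms: chloromethyl methyl ether (MOMCl), COCCl
Why: O-alkylation of the phenoxide (Williamson ether synthesis) should give a MOM ether that survives the boron aldol, hydride, hydrogenolysis and base, and is removed by the final acid step.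

Step 2
Reactants: 3 [4-(benzyloxy)phenoxy]acetic acid; 4 (R)-4-benzyl-1,3-oxazolidin-2-one
Product: 6 (R)-4-benzyl-3-{[4-(benzyloxy)phenoxy]acetyl}-1,3-oxazolidin-2-one, via mixed pivalic anhydride 5 (not isolated)
Conditions: PivCl, Et3N, THF, −20 °C; then LiCl, 4, rt
Reagents that add atoms: none
Why: N-acylation of the oxazolidinone by the mixed anhydride (LiCl-assisted) is the standard way to make Evans imides from aryloxy- and alkoxyacetic acids.

Step 3
Reactants: 6 imide; 2 aldehyde
Product: 8 (R)-4-benzyl-3-{(2R,3S)-2-[4-(benzyloxy)phenoxy]-3-[3,5-dimethoxy-4-(methoxymethoxy)phenyl]-3-hydroxypropanoyl}-1,3-oxazolidin-2-one, via Z-dibutylboron enolate 7 (not isolated)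
Conditions: Bu2BOTf, iPr2NEt, CH2Cl2, 0 °C; 2, −78 to 0 °C; then pH 7 buffer, MeOH, 30% H2O2, 0 °C
Reagents that add atoms: none
Why: Evans syn aldol: the Z-boron enolate 7 should react through a Zimmerman–Traxler chair on the face away from the benzyl group of the (R)-auxiliary, setting both new stereocentres at once as the syn (threo) pair, 2R,3S in the imide, which is 2S,3S at C2/C3 of the target.

Step 4
Reactants: 8 aldol imide
Product: 9 (1S,2S)-2-[4-(benzyloxy)phenoxy]-1-[3,5-dimethoxy-4-(methoxymethoxy)phenyl]propane-1,3-diol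
Conditions: LiBH4, MeOH (1 equiv), THF, 0 °C
Reagents that add atoms: none
Why: Reductive cleavage of the N-acyl oxazolidinone by LiBH4 should turn the imide carbonyl into the hydroxymethyl carbon and release the recoverable auxiliary without touching either stereocentre.

Step 5
Reactants: 9 diol
Product: 11 (1S,2S)-2-[4-(benzyloxy)phenoxy]-3-[(tert-butyldimethylsilyl)oxy]-1-[3,5-dimethoxy-4-(methoxymethoxy)phenyl]propyl acetate, via mono-TBS ether 10 (not isolated)
Conditions: TBSCl, imidazole, CH2Cl2, 0 °C; then Ac2O, pyridine, DMAP (cat.), rt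
Reagents that add atoms: tert-butyldimethylsilyl chloride (TBSCl), CC(C)(C)[Si](C)(C)Cl; acetic anhydride, CC(=O)OC(C)=O
Why: The primary hydroxyl should be silylated selectively (steric control) and the remaining hindered benzylic hydroxyl then acetylated, so that it cannot attack the ring in step 7 and can be unmasked by base in step 8.

Step 6
Reactants: 11 benzyl ether
Product: 12 (1S,2S)-3-[(tert-butyldimethylsilyl)oxy]-1-[3,5-dimethoxy-4-(methoxymethoxy)phenyl]-2-(4-hydroxyphenoxy)propyl acetate
Conditions: H2 (1 atm), Pd/C, EtOAc, rt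
Reagents that add atoms: none
Why: Hydrogenolysis of the phenolic benzyl ether should be much faster than C–O hydrogenolysis of the secondary benzylic acetate in neutral EtOAc, so stopping after one equivalent of H2 should free only the hydroquinone hydroxyl.

Step 7
Reactants: 12 phenol
Product: 13 (1S,2S)-3-[(tert-butyldimethylsilyl)oxy]-1-[3,5-dimethoxy-4-(methoxymethoxy)phenyl]-2-[(1-methoxy-4-oxocyclohexa-2,5-dien-1-yl)oxy]propyl acetate
Conditions: PhI(OAc)2, MeOH, 0 °C
Reagents that add atoms: methanol, CO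
Why: Oxidative dearomatisation of a p-alkoxyphenol by PhI(OAc)2 in methanol should give the mixed p-quinone monoketal, with methanol as the only nucleophile available because the benzylic oxygen is acetylated.

Step 8
Reactants: 13 quinone monoketal
Product: 16 (2S,3S)-2-{[(tert-butyldimethylsilyl)oxy]methyl}-3-[3,5-dimethoxy-4-(methoxymethoxy)phenyl]-2,3-dihydro-1,4-benzodioxin-6-ol, via hydroxy dienone ketal 14 (not isolated), via cis-fused oxa-Michael adduct 15 (not isolated)
Conditions: K2CO3 (0.3 equiv), MeOH, 0 °C to rt; pH 7 buffer work-up; then CSA (0.1 equiv), CH2Cl2, 0 °C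
Reagents that add atoms: none
Why: Proposed new method: catalytic methoxide removes the acetate of 13, and the freed C3 alkoxide of 14 adds in a 6-exo-trig oxa-Michael reaction to one of the two enone β-carbons next to the ketal carbon to give the cis-fused ketal 15; acid then ionises the methoxy ketal, the oxocarbenium ion loses the ring-fusion proton and the dienone tautomerises to the phenol, so the O4–C4a bond is made and the benzo ring is restored with loss of methanol. The closest known reaction types are the conjugate addition of heteroatom and carbon nucleophiles to p-quinone monoketals followed by acid-induced loss of methanol to 3-substituted 4-alkoxyphenols, and intramolecular oxa-Michael additions to cyclohexadienones; their tandem use to close a 1,4-benzodioxane is the new element. Only the dioxane ring is closed, in the 6-exo-trig mode, through the benzylic oxygen. No stereocentre of 16 is created here: C2 and C3 keep the aldol configuration because the acetate is cleaved at the acyl–oxygen bond and no bond to either carbon breaks, and the two ring-fusion centres of 15 are erased on aromatisation. The step needs regiocontrol (O4 on C4a, O1 on C8a para to the new C6 hydroxyl) and a choice between the two side-chain oxygens: ketals do not exchange under base, so O1 stays on the former ketal carbon while both β-carbons lead to the same arene, and the primary oxygen stays silylated while the benzylic oxygen is unmasked only after the ketal exists, which also rules out a spiro-dioxolane ketal.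

Step 9
Reactants: 16 phenol
Product: 17 (2S,3S)-2-{[(tert-butyldimethylsilyl)oxy]methyl}-3-[3,5-dimethoxy-4-(methoxymethoxy)phenyl]-2,3-dihydro-1,4-benzodioxin-6-yl trifluoromethanesulfonate
Conditions: PhNTf2, Et3N, DMAP (cat.), CH2Cl2, rt
Reagents that add atoms: N-phenylbis(trifluoromethanesulfonimide) (PhNTf2), O=S(=O)(N(c1ccccc1)S(=O)(=O)C(F)(F)F)C(F)(F)F
Why: O-sulfonylation of the phenol, the only free hydroxyl, should turn the helper OH into the cross-coupling handle at C6.

Step 10
Reactants: 17 aryl triflate; 18 (E)-2-(3,3-diethoxyprop-1-en-1-yl)-4,4,5,5-tetramethyl-1,3,2-dioxaborolane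
Product: 19 tert-butyl({(2S,3S)-6-[(E)-3,3-diethoxyprop-1-en-1-yl]-3-[3,5-dimethoxy-4-(methoxymethoxy)phenyl]-2,3-dihydro-1,4-benzodioxin-2-yl}methoxy)dimethylsilane
Conditions: PdCl2(dppf) (5 mol %), K3PO4, 1,4-dioxane/H2O, 80 °C
Reagents that add atoms: none
Why: Suzuki–Miyaura coupling of the aryl triflate with the E-alkenylboronate should transfer the alkene with retention of its E geometry and bring in the aldehyde as its diethyl acetal.

Step 11
Reactants: 19 protected acetal
Product: 20 (E)-3-[(2S,3S)-2-(hydroxymethyl)-3-(4-hydroxy-3,5-dimethoxyphenyl)-2,3-dihydro-1,4-benzodioxin-6-yl]prop-2-enal (target)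
Conditions: 2 M HCl aq, THF, rt to 40 °C
Reagents that add atoms: water, O
Why: Aqueous acid should hydrolyse the allylic acetal to the enal and cleave the MOM and primary TBS ethers in one operation (acetal hydrolysis), and the trans arrangement at C2/C3 is the thermodynamically preferred one.

**Compound list**

1 | syringaldehyde (4-hydroxy-3,5-dimethoxybenzaldehyde) | COc1cc(C=O)cc(OC)c1O | starting material
2 | 3,5-dimethoxy-4-(methoxymethoxy)benzaldehyde | COCOc1c(OC)cc(C=O)cc1OC | intermediate
3 | [4-(benzyloxy)phenoxy]acetic acid | OC(=O)COc1ccc(OCc2ccccc2)cc1 | starting material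
4 | (R)-4-benzyl-1,3-oxazolidin-2-one | O=C1N[C@H](Cc2ccccc2)CO1 | starting material
5 | [4-(benzyloxy)phenoxy]acetic pivalic anhydride (formed in the flask) | CC(C)(C)C(=O)OC(=O)COc1ccc(OCc2ccccc2)cc1 | intermediate
6 | (R)-4-benzyl-3-{[4-(benzyloxy)phenoxy]acetyl}-1,3-oxazolidin-2-one | O=C(COc1ccc(OCc2ccccc2)cc1)N1[C@H](Cc2ccccc2)COC1=O | intermediate
7 | Z-dibutylboron enolate of 6 (formed in the flask) | CCCCB(CCCC)O/C(=C\Oc1ccc(OCc2ccccc2)cc1)N1[C@H](Cc2ccccc2)COC1=O | intermediate
8 | (R)-4-benzyl-3-{(2R,3S)-2-[4-(benzyloxy)phenoxy]-3-[3,5-dimethoxy-4-(methoxymethoxy)phenyl]-3-hydroxypropanoyl}-1,3-oxazolidin-2-one | COCOc1c(OC)cc(cc1OC)[C@H](O)[C@@H](Oc1ccc(OCc2ccccc2)cc1)C(=O)N1[C@H](Cc2ccccc2)COC1=O | intermediate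
9 | (1S,2S)-2-[4-(benzyloxy)phenoxy]-1-[3,5-dimethoxy-4-(methoxymethoxy)phenyl]propane-1,3-diol | COCOc1c(OC)cc(cc1OC)[C@H](O)[C@@H](Oc1ccc(OCc2ccccc2)cc1)CO | intermediate
10 | (1S,2S)-2-[4-(benzyloxy)phenoxy]-3-[(tert-butyldimethylsilyl)oxy]-1-[3,5-dimethoxy-4-(methoxymethoxy)phenyl]propan-1-ol (formed in the flask) | COCOc1c(OC)cc(cc1OC)[C@H](O)[C@@H](Oc1ccc(OCc2ccccc2)cc1)CO[Si](C)(C)C(C)(C)C | intermediate
11 | (1S,2S)-2-[4-(benzyloxy)phenoxy]-3-[(tert-butyldimethylsilyl)oxy]-1-[3,5-dimethoxy-4-(methoxymethoxy)phenyl]propyl acetate | COCOc1c(OC)cc(cc1OC)[C@H](OC(C)=O)[C@@H](Oc1ccc(OCc2ccccc2)cc1)CO[Si](C)(C)C(C)(C)C | intermediate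
12 | (1S,2S)-3-[(tert-butyldimethylsilyl)oxy]-1-[3,5-dimethoxy-4-(methoxymethoxy)phenyl]-2-(4-hydroxyphenoxy)propyl acetate | COCOc1c(OC)cc(cc1OC)[C@H](OC(C)=O)[C@@H](Oc1ccc(O)cc1)CO[Si](C)(C)C(C)(C)C | intermediate
13 | (1S,2S)-3-[(tert-butyldimethylsilyl)oxy]-1-[3,5-dimethoxy-4-(methoxymethoxy)phenyl]-2-[(1-methoxy-4-oxocyclohexa-2,5-dien-1-yl)oxy]propyl acetate | COCOc1c(OC)cc(cc1OC)[C@H](OC(C)=O)[C@@H](OC1(OC)C=CC(=O)C=C1)CO[Si](C)(C)C(C)(C)C | intermediate
14 | 4-{[(1S,2S)-3-[(tert-butyldimethylsilyl)oxy]-1-[3,5-dimethoxy-4-(methoxymethoxy)phenyl]-1-hydroxypropan-2-yl]oxy}-4-methoxycyclohexa-2,5-dien-1-one (formed in the flask) | COCOc1c(OC)cc(cc1OC)[C@H](O)[C@@H](OC1(OC)C=CC(=O)C=C1)CO[Si](C)(C)C(C)(C)C | intermediate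
15 | (2S,3S)-2-{[(tert-butyldimethylsilyl)oxy]methyl}-3-[3,5-dimethoxy-4-(methoxymethoxy)phenyl]-8a-methoxy-2,3,4a,8a-tetrahydro-1,4-benzodioxin-6(5H)-one, cis ring fusion, ring-fusion configuration not controlled (formed in the flask) | COCOc1c(OC)cc(cc1OC)[C@@H]1OC2CC(=O)C=CC2(OC)O[C@H]1CO[Si](C)(C)C(C)(C)C | intermediate
16 | (2S,3S)-2-{[(tert-butyldimethylsilyl)oxy]methyl}-3-[3,5-dimethoxy-4-(methoxymethoxy)phenyl]-2,3-dihydro-1,4-benzodioxin-6-ol | COCOc1c(OC)cc(cc1OC)[C@@H]1Oc2cc(O)ccc2O[C@H]1CO[Si](C)(C)C(C)(C)C | intermediate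
17 | (2S,3S)-2-{[(tert-butyldimethylsilyl)oxy]methyl}-3-[3,5-dimethoxy-4-(methoxymethoxy)phenyl]-2,3-dihydro-1,4-benzodioxin-6-yl trifluoromethanesulfonate | COCOc1c(OC)cc(cc1OC)[C@@H]1Oc2cc(OS(=O)(=O)C(F)(F)F)ccc2O[C@H]1CO[Si](C)(C)C(C)(C)C | intermediate
18 | (E)-2-(3,3-diethoxyprop-1-en-1-yl)-4,4,5,5-tetramethyl-1,3,2-dioxaborolane | CCOC(OCC)/C=C/B1OC(C)(C)C(C)(C)O1 | starting material
19 | tert-butyl({(2S,3S)-6-[(E)-3,3-diethoxyprop-1-en-1-yl]-3-[3,5-dimethoxy-4-(methoxymethoxy)phenyl]-2,3-dihydro-1,4-benzodioxin-2-yl}methoxy)dimethylsilane | COCOc1c(OC)cc(cc1OC)[C@@H]1Oc2cc(/C=C/C(OCC)OCC)ccc2O[C@H]1CO[Si](C)(C)C(C)(C)C | intermediate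
20 | (E)-3-[(2S,3S)-2-(hydroxymethyl)-3-(4-hydroxy-3,5-dimethoxyphenyl)-2,3-dihydro-1,4-benzodioxin-6-yl]prop-2-enal | COc1cc([C@@H]2Oc3cc(/C=C/C=O)ccc3O[C@H]2CO)cc(OC)c1O | target

**Count and risks**

Total steps: 11. Longest linear sequence: 10 steps (steps 1 and 3–11 from 1, or steps 2–11 from 3).

Steps most likely to fail:

1. Step 8. The acid-induced aromatisation may be outrun by retro-Michael opening and ketal exchange, with loss of the tethered oxygen instead of methanol. The silyl group may also migrate to the benzylic alkoxide, so that the primary oxygen adds. Fallback with known chemistry, setting out from 4 and 2 and returning at 16: commercial 4-(benzyloxy)phenol would be brominated ortho to the hydroxyl (NBS, CH2Cl2, 0 °C) to 4-(benzyloxy)-2-bromophenol F1 and O-alkylated with bromoacetic acid (NaOH aq, reflux) to [4-(benzyloxy)-2-bromophenoxy]acetic acid F2. This acid would be taken through the conditions of steps 2 to 4 with 4 and 2, giving the bromo imide F3, the syn-aldol adduct F4 and the bromo diol F5. Primary silylation (TBSCl, imidazole) would give the bromo alcohol F6. Intramolecular C–O coupling of the secondary alcohol with the aryl bromide (Buchwald–Hartwig etherification; Pd(OAc)2, 2-(di-tert-butylphosphino)-1,1'-binaphthyl, Cs2CO3, toluene, 70 °C) would close the same O4–C4a bond to the 6-benzyloxy benzodioxane F7. Hydrogenolysis (H2, Pd/C, EtOAc) would then give 16.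

2. Step 6. Over-reduction may occur, that is hydrogenolytic loss of the electron-rich benzylic acetate along with the benzyl ether. Fallback setting out from 9 and returning at 12: silylation alone would give 10, now isolated. Hydrogenolysis at this stage, where C1 carries a free hydroxyl and no ester, would give the phenol alcohol F8. Acetylation of both hydroxyls (Ac2O, pyridine, DMAP) would give the diacetate F9. Chemoselective cleavage of the aryl acetate (NH4OAc, aqueous MeOH, rt) would then leave the benzylic acetate in place and give 12.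

3. Step 11. Under the acid needed for MOM removal, C3 may epimerise through a p-quinone methide or the enal may degrade. Fallback setting out from 17 and returning at 20: the MOM and TBS groups would be removed before the enal exists (3 M HCl aq, THF, 40 °C), giving the triflate diol phenol F10. Suzuki–Miyaura coupling of F10 with 18 (PdCl2(dppf), excess K3PO4, 1,4-dioxane/H2O) would give the unprotected acetal F11 in the flask. A brief work-up at pH 3 would hydrolyse only the acetal and give 20.

**Further compounds**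

F1 | step 8 | 4-(benzyloxy)-2-bromophenol | Oc1ccc(OCc2ccccc2)cc1Br
F2 | step 8 | [4-(benzyloxy)-2-bromophenoxy]acetic acid | OC(=O)COc1ccc(OCc2ccccc2)cc1Br
F3 | step 8 | (R)-4-benzyl-3-{[4-(benzyloxy)-2-bromophenoxy]acetyl}-1,3-oxazolidin-2-one | O=C(COc1ccc(OCc2ccccc2)cc1Br)N1[C@H](Cc2ccccc2)COC1=O
F4 | step 8 | (R)-4-benzyl-3-{(2R,3S)-2-[4-(benzyloxy)-2-bromophenoxy]-3-[3,5-dimethoxy-4-(methoxymethoxy)phenyl]-3-hydroxypropanoyl}-1,3-oxazolidin-2-one | COCOc1c(OC)cc(cc1OC)[C@H](O)[C@@H](Oc1ccc(OCc2ccccc2)cc1Br)C(=O)N1[C@H](Cc2ccccc2)COC1=O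
F5 | step 8 | (1S,2S)-2-[4-(benzyloxy)-2-bromophenoxy]-1-[3,5-dimethoxy-4-(methoxymethoxy)phenyl]propane-1,3-diol | COCOc1c(OC)cc(cc1OC)[C@H](O)[C@@H](Oc1ccc(OCc2ccccc2)cc1Br)CO
F6 | step 8 | (1S,2S)-2-[4-(benzyloxy)-2-bromophenoxy]-3-[(tert-butyldimethylsilyl)oxy]-1-[3,5-dimethoxy-4-(methoxymethoxy)phenyl]propan-1-ol | COCOc1c(OC)cc(cc1OC)[C@H](O)[C@@H](Oc1ccc(OCc2ccccc2)cc1Br)CO[Si](C)(C)C(C)(C)C
F7 | step 8 | (2S,3S)-6-(benzyloxy)-2-{[(tert-butyldimethylsilyl)oxy]methyl}-3-[3,5-dimethoxy-4-(methoxymethoxy)phenyl]-2,3-dihydro-1,4-benzodioxine | COCOc1c(OC)cc(cc1OC)[C@@H]1Oc2cc(OCc3ccccc3)ccc2O[C@H]1CO[Si](C)(C)C(C)(C)C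
F8 | step 6 | (1S,2S)-3-[(tert-butyldimethylsilyl)oxy]-1-[3,5-dimethoxy-4-(methoxymethoxy)phenyl]-2-(4-hydroxyphenoxy)propan-1-ol | COCOc1c(OC)cc(cc1OC)[C@H](O)[C@@H](Oc1ccc(O)cc1)CO[Si](C)(C)C(C)(C)C
F9 | step 6 | 4-{[(1S,2S)-1-acetoxy-3-[(tert-butyldimethylsilyl)oxy]-1-[3,5-dimethoxy-4-(methoxymethoxy)phenyl]propan-2-yl]oxy}phenyl acetate | COCOc1c(OC)cc(cc1OC)[C@H](OC(C)=O)[C@@H](Oc1ccc(OC(C)=O)cc1)CO[Si](C)(C)C(C)(C)C
F10 | step 11 | (2S,3S)-2-(hydroxymethyl)-3-(4-hydroxy-3,5-dimethoxyphenyl)-2,3-dihydro-1,4-benzodioxin-6-yl trifluoromethanesulfonate | COc1cc(cc(OC)c1O)[C@@H]1Oc2cc(OS(=O)(=O)C(F)(F)F)ccc2O[C@H]1CO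
F11 | step 11 | {(2S,3S)-6-[(E)-3,3-diethoxyprop-1-en-1-yl]-3-(4-hydroxy-3,5-dimethoxyphenyl)-2,3-dihydro-1,4-benzodioxin-2-yl}methanol | COc1cc(cc(OC)c1O)[C@@H]1Oc2cc(/C=C/C(OCC)OCC)ccc2O[C@H]1CO
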